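**Retrosynthetic overview**

- Feature: the only stereocentre is a CH that carries ring B (4-hydroxyphenyl) and ring C (2,4-dihydroxyphenyl with a side arm at C5). Without its C2 oxygen and C5 arm, ring C is ring B again, so the centre maps onto a prochiral bis(4-oxyphenyl)methine.
- Late disconnections: hydrogenation of a C=C with loss of all benzyl groups, then the Heck bond between C5 of ring C and the vinyl ketone that carries ring D.
- Ring A–CH2 bond: aryl Grignard on a Weinreb amide, with the carbonyl then reduced away. The amide and the free ring-C phenol (which steers bromination to C5) come from opening a 4-aryl-dihydrocoumarin.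
- Key disconnection: the aryl C–O bond of that lactone, formed by ligand-controlled C–H lactonisation of achiral 3,3-bis[4-(benzyloxy)phenyl]propanoic acid, itself made from 4,4'-dihydroxybenzophenone by olefination and reduction.
- Ring order: the lactone is the only ring formed (step 4) and is opened again in step 5. Rings A to D are bought as arenes: B and C together in the benzophenone, A in the bromophenol, D in the acetophenone.

Key step: step 4

Assumption: the ring sense chosen by a given amino acid ligand on this homologated acid cannot be predicted with confidence; the route is written with N-Boc-L-isoleucine and would use the D-configured ligand instead if a first run delivers the 4S lactone.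

**Route**

Step 1
Reactants: 1 4,4'-dihydroxybenzophenone
Product: 2 4,4'-bis(benzyloxy)benzophenone
Conditions: BnBr (2.4 equiv), K2CO3, DMF, 60 °C
Reagents that add atoms: benzyl bromide, BrCc1ccccc1
Why: Williamson etherification of both phenoxides should proceed cleanly, the ketone being inert to carbonate.

Step 2
Reactants: 2 4,4'-bis(benzyloxy)benzophenone; 3 trimethyl phosphonoacetate
Product: 4 methyl 3,3-bis[4-(benzyloxy)phenyl]prop-2-enoate
Conditions: NaH, DME, 0 °C → reflux (excess of 3)
Reagents that add atoms: none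
Why: Horner–Wadsworth–Emmons olefination; the electron-rich diaryl ketone is slow, so excess phosphonate anion and heat are used, and no alkene geometry arises because the two aryl groups are identical.

Step 3
Reactants: 4 methyl 3,3-bis[4-(benzyloxy)phenyl]prop-2-enoate
Product: 6 3,3-bis[4-(benzyloxy)phenyl]propanoic acid, via saturated methyl ester 5 (not isolated)
Conditions: Mg turnings, MeOH–THF, 0 °C → rt; then 2 M aq NaOH, 60 °C; aq HCl
Reagents that add atoms: sodium hydroxide, [Na+].[OH-]
Why: electron-transfer conjugate reduction of the β,β-diaryl acrylate by Mg in methanol leaves aryl benzyl ethers alone (which catalytic hydrogenation would not), and saponification in the same flask should give the achiral acid.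

Step 4
Reactants: 6 3,3-bis[4-(benzyloxy)phenyl]propanoic acid
Product: 7 (4R)-7-(benzyloxy)-4-[4-(benzyloxy)phenyl]-3,4-dihydro-2H-chromen-2-one
Conditions: Pd(OAc)2 (10 mol%), Boc-L-Ile-OH (40 mol%), PhI(OAc)2 (1.5 equiv), KOAc (2 equiv), t-BuOH, 80 °C
Reagents that add atoms: none
Why: Proposed new method: the potassium carboxylate of 6 binds divalent palladium carrying the mono-N-protected amino acid, whose carbamate serves as internal base in a concerted metalation–deprotonation at an ortho C–H of one of the two enantiotopic 4-benzyloxyphenyl rings to give a seven-membered aryl–palladium carboxylate; PhI(OAc)2 oxidises this to tetravalent palladium and C(sp2)–O reductive elimination releases the lactone and divalent palladium. The closest known reaction type is the enantioselective Pd(OAc)2/Boc-amino acid C–H activation/C–O lactonisation of 2,2-diarylacetic acids to benzofuran-2-ones, supported by carboxylate-directed ortho C–H functionalisation of 3-arylpropanoic acids; the present substrate has one more methylene between carboxylate and methine. The six-membered lactone ring is closed by bond formation between the carboxylate oxygen and the ring carbon ortho to the methine, out of the seven-membered palladacycle, and the geminal diaryl substitution should favour the folded conformer needed. The C4 centre is not touched; it becomes stereogenic only because one ring is oxygenated, and its 4R configuration is controlled by the chiral ligand choosing between the two rings in the C–H cleavage step. The step needs ring selectivity, ortho selectivity and mono-oxygenation: the two ortho C–H bonds of each ring are equivalent, only ortho positions are within reach of the carboxylate-bound metal, and lactonisation consumes the directing carboxylate so the second ring cannot react. Direct oxidant-induced ipso spirolactonisation of the electron-rich rings should be held back by keeping both phenols as benzyl ethers and by the non-acidic t-BuOH/KOAc medium.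

Step 5
Reactants: 7 (4R)-7-(benzyloxy)-4-[4-(benzyloxy)phenyl]-3,4-dihydro-2H-chromen-2-one
Product: 8 (3R)-3-[4-(benzyloxy)-2-hydroxyphenyl]-3-[4-(benzyloxy)phenyl]-N-methoxy-N-methylpropanamide
Conditions: MeNH(OMe)·HCl, AlMe3, CH2Cl2, 0 °C → rt; cold 1 M HCl work-up
Reagents that add atoms: N,O-dimethylhydroxylamine hydrochloride, CNOC.Cl
Why: Weinreb aminolysis of the reactive aryl ester by the aluminium amide opens the lactone and frees the ring-C phenol; the stereocentre is β to the carbonyl and cannot epimerise.

Step 6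
Reactants: 8 (3R)-3-[4-(benzyloxy)-2-hydroxyphenyl]-3-[4-(benzyloxy)phenyl]-N-methoxy-N-methylpropanamide
Product: 9 (3R)-3-[4-(benzyloxy)-5-bromo-2-hydroxyphenyl]-3-[4-(benzyloxy)phenyl]-N-methoxy-N-methylpropanamide
Conditions: NBS (1.0 equiv), MeCN, −20 → 0 °C
Reagents that add atoms: N-bromosuccinimide, O=C1CCC(=O)N1Br
Why: electrophilic aromatic bromination should go to C5 of ring C, which is para to the free hydroxyl and ortho to the benzyloxy group; the site between the two oxygens is crowded, and ring B carries only one ether and is much less activated.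

Step 7
Reactants: 9 (3R)-3-[4-(benzyloxy)-5-bromo-2-hydroxyphenyl]-3-[4-(benzyloxy)phenyl]-N-methoxy-N-methylpropanamide
Product: 10 (3R)-3-[2,4-bis(benzyloxy)-5-bromophenyl]-3-[4-(benzyloxy)phenyl]-N-methoxy-N-methylpropanamide
Conditions: BnBr, K2CO3, DMF, rt
Reagents that add atoms: benzyl bromide, BrCc1ccccc1
Why: Williamson etherification caps the phenol before organometallic chemistry; the Weinreb amide is too poor an electrophile to relactonise with phenoxide under these mild basic conditions.

Step 8
Reactants: 11 4-bromo-3-methoxyphenol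
Product: 12 4-(benzyloxy)-1-bromo-2-methoxybenzene
Conditions: BnBr, K2CO3, acetone, reflux
Reagents that add atoms: benzyl bromide, BrCc1ccccc1
Why: Williamson etherification gives the ring-A bromide with methoxy ortho and benzyloxy para to bromine, the pattern of ring A.

Step 9
Reactants: 12 4-(benzyloxy)-1-bromo-2-methoxybenzene; 10 (3R)-3-[2,4-bis(benzyloxy)-5-bromophenyl]-3-[4-(benzyloxy)phenyl]-N-methoxy-N-methylpropanamide
Product: 14 (3R)-1-[4-(benzyloxy)-2-methoxyphenyl]-3-[2,4-bis(benzyloxy)-5-bromophenyl]-3-[4-(benzyloxy)phenyl]propan-1-one, via arylmagnesium bromide 13 (not isolated)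
Conditions: 12, Mg turnings, I2 (cat.), THF, reflux; then 10, THF, 0 °C → rt; 1 M HCl work-up
Reagents that add atoms: magnesium, [Mg] (kept only in intermediate 13)
Why: Grignard addition to the Weinreb amide stops at the chelated tetrahedral adduct and gives the ketone on work-up; an aryl Grignard should not exchange with the electron-rich aryl bromide of 10 at this temperature, which is why magnesium is chosen over lithium.

Step 10
Reactants: 14 (3R)-1-[4-(benzyloxy)-2-methoxyphenyl]-3-[2,4-bis(benzyloxy)-5-bromophenyl]-3-[4-(benzyloxy)phenyl]propan-1-one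
Product: 15 (3R)-1-[4-(benzyloxy)-2-methoxyphenyl]-3-[2,4-bis(benzyloxy)-5-bromophenyl]-3-[4-(benzyloxy)phenyl]propan-1-ol (mixture of C1 epimers)
Conditions: NaBH4, THF–MeOH, 0 °C → rt
Reagents that add atoms: none
Why: borohydride reduction of the aryl ketone; the new carbinol centre is removed in the next step, so its configuration does not matter.

Step 11
Reactants: 15 (3R)-1-[4-(benzyloxy)-2-methoxyphenyl]-3-[2,4-bis(benzyloxy)-5-bromophenyl]-3-[4-(benzyloxy)phenyl]propan-1-ol
Product: 16 1,5-bis(benzyloxy)-2-bromo-4-[(1R)-3-[4-(benzyloxy)-2-methoxyphenyl]-1-[4-(benzyloxy)phenyl]propyl]benzene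
Conditions: Et3SiH (3 equiv), CF3CO2H (5 equiv), CH2Cl2, −20 → 0 °C
Reagents that add atoms: none
Why: ionic hydrogenation; the alcohol ionises readily to a cation stabilised by the ortho-methoxy and para-benzyloxy groups of ring A and is trapped by silane hydride, while the stereocentre two carbons away is not involved and the aryl bromide and benzyl ethers should survive the cold, dilute acid.

Step 12
Reactants: 17 4'-(benzyloxy)acetophenone
Product: 18 1-[4-(benzyloxy)phenyl]prop-2-en-1-one
Conditions: (CH2O)n, i-Pr2NH·CF3CO2H (1 equiv), CF3CO2H (cat.), THF, reflux; used at once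
Reagents that add atoms: paraformaldehyde (as formaldehyde), C=O
Why: Mannich-type α-methylenation of the aryl methyl ketone, in which the bulky amine eliminates in situ to give the aryl vinyl ketone.

Step 13
Reactants: 16 1,5-bis(benzyloxy)-2-bromo-4-[(1R)-3-[4-(benzyloxy)-2-methoxyphenyl]-1-[4-(benzyloxy)phenyl]propyl]benzene; 18 1-[4-(benzyloxy)phenyl]prop-2-en-1-one
Product: 19 (2E)-1-[4-(benzyloxy)phenyl]-3-{2,4-bis(benzyloxy)-5-[(1R)-3-[4-(benzyloxy)-2-methoxyphenyl]-1-[4-(benzyloxy)phenyl]propyl]phenyl}prop-2-en-1-one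
Conditions: Pd(OAc)2 (5 mol%), [HP(t-Bu)3]BF4 (10 mol%), Cy2NMe, 1,4-dioxane, 70 °C; 18 added in portions
Reagents that add atoms: none
Why: Heck reaction; the bulky electron-rich phosphine lets zerovalent palladium insert into the electron-rich aryl bromide at moderate temperature, and insertion at the terminal carbon of the enone followed by β-hydride elimination should give the E-enone.

Step 14
Reactants: 19 (2E)-1-[4-(benzyloxy)phenyl]-3-{2,4-bis(benzyloxy)-5-[(1R)-3-[4-(benzyloxy)-2-methoxyphenyl]-1-[4-(benzyloxy)phenyl]propyl]phenyl}prop-2-en-1-one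
Product: 20 3-{2,4-dihydroxy-5-[(1R)-3-(4-hydroxy-2-methoxyphenyl)-1-(4-hydroxyphenyl)propyl]phenyl}-1-(4-hydroxyphenyl)propan-1-one (CNP0253987.1)
Conditions: H2 (1 atm), 10% Pd/C, EtOAc–MeOH, rt, stopped at full debenzylation
Reagents that add atoms: none
Why: catalytic hydrogenation saturates the enone C=C and hydrogenolyses all five benzyl ethers in one operation, while the electron-rich 4-oxyphenyl ketone should resist reduction under neutral conditions at ambient pressure; the methyl ether and the stereocentre are untouched.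

**Compound list**

1 | 4,4'-dihydroxybenzophenone | O=C(c1ccc(O)cc1)c1ccc(O)cc1 | starting material
2 | 4,4'-bis(benzyloxy)benzophenone | O=C(c1ccc(OCc2ccccc2)cc1)c1ccc(OCc2ccccc2)cc1 | intermediate
3 | trimethyl phosphonoacetate | COC(=O)CP(=O)(OC)OC | starting material
4 | methyl 3,3-bis[4-(benzyloxy)phenyl]prop-2-enoate | COC(=O)C=C(c1ccc(OCc2ccccc2)cc1)c1ccc(OCc2ccccc2)cc1 | intermediate
5 | methyl 3,3-bis[4-(benzyloxy)phenyl]propanoate (not isolated) | COC(=O)CC(c1ccc(OCc2ccccc2)cc1)c1ccc(OCc2ccccc2)cc1 | intermediate
6 | 3,3-bis[4-(benzyloxy)phenyl]propanoic acid | OC(=O)CC(c1ccc(OCc2ccccc2)cc1)c1ccc(OCc2ccccc2)cc1 | intermediate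
7 | (4R)-7-(benzyloxy)-4-[4-(benzyloxy)phenyl]-3,4-dihydro-2H-chromen-2-one | O=C1C[C@H](c2ccc(OCc3ccccc3)cc2)c2ccc(OCc3ccccc3)cc2O1 | intermediate
8 | (3R)-3-[4-(benzyloxy)-2-hydroxyphenyl]-3-[4-(benzyloxy)phenyl]-N-methoxy-N-methylpropanamide | CON(C)C(=O)C[C@H](c1ccc(OCc2ccccc2)cc1)c1ccc(OCc2ccccc2)cc1O | intermediate
9 | (3R)-3-[4-(benzyloxy)-5-bromo-2-hydroxyphenyl]-3-[4-(benzyloxy)phenyl]-N-methoxy-N-methylpropanamide | CON(C)C(=O)C[C@H](c1ccc(OCc2ccccc2)cc1)c1cc(Br)c(OCc2ccccc2)cc1O | intermediate
10 | (3R)-3-[2,4-bis(benzyloxy)-5-bromophenyl]-3-[4-(benzyloxy)phenyl]-N-methoxy-N-methylpropanamide | CON(C)C(=O)C[C@H](c1ccc(OCc2ccccc2)cc1)c1cc(Br)c(OCc2ccccc2)cc1OCc1ccccc1 | intermediate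
11 | 4-bromo-3-methoxyphenol | COc1cc(O)ccc1Br | starting material
12 | 4-(benzyloxy)-1-bromo-2-methoxybenzene | COc1cc(OCc2ccccc2)ccc1Br | intermediate
13 | [4-(benzyloxy)-2-methoxyphenyl]magnesium bromide (not isolated) | COc1cc(OCc2ccccc2)ccc1[Mg]Br | intermediate
14 | (3R)-1-[4-(benzyloxy)-2-methoxyphenyl]-3-[2,4-bis(benzyloxy)-5-bromophenyl]-3-[4-(benzyloxy)phenyl]propan-1-one | COc1cc(OCc2ccccc2)ccc1C(=O)C[C@H](c1ccc(OCc2ccccc2)cc1)c1cc(Br)c(OCc2ccccc2)cc1OCc1ccccc1 | intermediate
15 | (3R)-1-[4-(benzyloxy)-2-methoxyphenyl]-3-[2,4-bis(benzyloxy)-5-bromophenyl]-3-[4-(benzyloxy)phenyl]propan-1-ol, C1 epimers | COc1cc(OCc2ccccc2)ccc1C(O)C[C@H](c1ccc(OCc2ccccc2)cc1)c1cc(Br)c(OCc2ccccc2)cc1OCc1ccccc1 | intermediate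
16 | 1,5-bis(benzyloxy)-2-bromo-4-[(1R)-3-[4-(benzyloxy)-2-methoxyphenyl]-1-[4-(benzyloxy)phenyl]propyl]benzene | COc1cc(OCc2ccccc2)ccc1CC[C@H](c1ccc(OCc2ccccc2)cc1)c1cc(Br)c(OCc2ccccc2)cc1OCc1ccccc1 | intermediate
17 | 4'-(benzyloxy)acetophenone | CC(=O)c1ccc(OCc2ccccc2)cc1 | starting material
18 | 1-[4-(benzyloxy)phenyl]prop-2-en-1-one | C=CC(=O)c1ccc(OCc2ccccc2)cc1 | intermediate
19 | (2E)-1-[4-(benzyloxy)phenyl]-3-{2,4-bis(benzyloxy)-5-[(1R)-3-[4-(benzyloxy)-2-methoxyphenyl]-1-[4-(benzyloxy)phenyl]propyl]phenyl}prop-2-en-1-one | COc1cc(OCc2ccccc2)ccc1CC[C@H](c1ccc(OCc2ccccc2)cc1)c1cc(/C=C/C(=O)c2ccc(OCc3ccccc3)cc2)c(OCc2ccccc2)cc1OCc1ccccc1 | intermediate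
20 | 3-{2,4-dihydroxy-5-[(1R)-3-(4-hydroxy-2-methoxyphenyl)-1-(4-hydroxyphenyl)propyl]phenyl}-1-(4-hydroxyphenyl)propan-1-one | COc1cc(O)ccc1CC[C@H](c1ccc(O)cc1)c1cc(CCC(=O)c2ccc(O)cc2)c(O)cc1O | target

**Step count**

Total: 14 steps. Longest linear sequence: 12 steps (steps 1–7, 9–11, 13, 14).

**Steps most likely to fail**

1. Step 4 (proposed new method). C–H cleavage through the larger palladacycle may be slow or may discriminate poorly between the two rings, and the iodine oxidant may instead attack the electron-rich arenes by dearomatising ipso lactonisation. A modest enantiomeric excess could be raised by recrystallising 7 or 8. The fallback uses known chemistry, sets out from phosphonate 3 and returns at 10. Horner–Wadsworth–Emmons reaction of 3 with commercial 2,4-bis(benzyloxy)benzaldehyde (NaH, THF) would give methyl (2E)-3-[2,4-bis(benzyloxy)phenyl]prop-2-enoate F1. Rhodium-catalysed enantioselective 1,4-addition of 4-(benzyloxy)phenylboronic acid (Rh(acac)(C2H4)2, BINAP of the enantiomer that gives 3R, dioxane–H2O, 90 °C) would give methyl (3R)-3-[2,4-bis(benzyloxy)phenyl]-3-[4-(benzyloxy)phenyl]propanoate F2. Treatment with MeNH(OMe)·HCl and i-PrMgCl (THF, −10 °C) would give (3R)-3-[2,4-bis(benzyloxy)phenyl]-3-[4-(benzyloxy)phenyl]-N-methoxy-N-methylpropanamide F3. Bromination with NBS (MeCN, 0 °C), para to the 2-benzyloxy group of the doubly activated ring, would then give 10.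

2. Step 13. Oxidative addition into the hindered, doubly oxygenated aryl bromide may be slow while the aryl vinyl ketone polymerises or adds nucleophiles. The fallback sets out from 16 and returns at 19. Bromine–lithium exchange (n-BuLi, THF, −78 °C) and quenching with DMF would give 2,4-bis(benzyloxy)-5-[(1R)-3-[4-(benzyloxy)-2-methoxyphenyl]-1-[4-(benzyloxy)phenyl]propyl]benzaldehyde F4. Claisen–Schmidt condensation of F4 with acetophenone 17 (KOH, EtOH–THF, rt) would give enone 19 without any vinyl ketone.

3. Step 11. The benzylic cation may be captured by the ortho benzyloxy oxygen of ring C with loss of benzyl (closure to a 2,4-diarylchroman), or benzyl ethers may be partly cleaved by the acid. The fallback avoids the cation, sets out from ketone 14 and returns at 16. Condensation with TsNHNH2 (EtOH, 70 °C) would give N'-[(3R)-1-[4-(benzyloxy)-2-methoxyphenyl]-3-[2,4-bis(benzyloxy)-5-bromophenyl]-3-[4-(benzyloxy)phenyl]propylidene]-4-methylbenzenesulfonohydrazide F5. Reduction with catecholborane (CHCl3, 0 °C) and then NaOAc·3H2O at reflux would expel sulfinate and dinitrogen from the diazene and give 16 under nearly neutral conditions.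

**Further compounds**

F1 | step 4 | methyl (2E)-3-[2,4-bis(benzyloxy)phenyl]prop-2-enoate | COC(=O)/C=C/c1ccc(OCc2ccccc2)cc1OCc1ccccc1
F2 | step 4 | methyl (3R)-3-[2,4-bis(benzyloxy)phenyl]-3-[4-(benzyloxy)phenyl]propanoate | COC(=O)C[C@H](c1ccc(OCc2ccccc2)cc1)c1ccc(OCc2ccccc2)cc1OCc1ccccc1
F3 | step 4 | (3R)-3-[2,4-bis(benzyloxy)phenyl]-3-[4-(benzyloxy)phenyl]-N-methoxy-N-methylpropanamide | CON(C)C(=O)C[C@H](c1ccc(OCc2ccccc2)cc1)c1ccc(OCc2ccccc2)cc1OCc1ccccc1
F4 | step 13 | 2,4-bis(benzyloxy)-5-[(1R)-3-[4-(benzyloxy)-2-methoxyphenyl]-1-[4-(benzyloxy)phenyl]propyl]benzaldehyde | COc1cc(OCc2ccccc2)ccc1CC[C@H](c1ccc(OCc2ccccc2)cc1)c1cc(C=O)c(OCc2ccccc2)cc1OCc1ccccc1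
F5 | step 11 | N'-[(3R)-1-[4-(benzyloxy)-2-methoxyphenyl]-3-[2,4-bis(benzyloxy)-5-bromophenyl]-3-[4-(benzyloxy)phenyl]propylidene]-4-methylbenzenesulfonohydrazide | COc1cc(OCc2ccccc2)ccc1C(C[C@H](c1ccc(OCc2ccccc2)cc1)c1cc(Br)c(OCc2ccccc2)cc1OCc1ccccc1)=NNS(=O)(=O)c1ccc(C)cc1
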